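## Retrosynthetic overview

1. Xestin A (ring atoms O1, O2, C3–C6 of the 3,6-dihydro-1,2-dioxine, O1 on C6) is cut at O2–C3 and C4=C5 together. This gives an (R)-α-methoxy-α-(silylperoxy) aldehyde (C5, C6, O1, O2 and the C18 dienyl chain) and an allylic phosphonium salt holding C3, C4 and the CH2CO2Me arm. Forward: peroxide oxa-Michael addition, then ring-closing Wittig olefination in the same flask.
2. Enabling feature: hydroperoxide oxygen O2 and aldehyde carbon C5 sit 1,4 to each other on the quaternary peroxyketal carbon C6, and the C4=C5 alkene lies inside the six-membered dioxine ring. A C3=C4 unit that is electrophilic at C3 and becomes a phosphonium ylide at C4 can therefore be clasped between O2 and C5, and the ring size dictates the cis alkene.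
3. The aldehyde comes from an 8-phenylmenthyl α-methoxy ester: C6 is set by O2 capture of its lithium enolate (auxiliary control), followed by O-silylation and i-Bu2AlH reduction. The ester comes from the auxiliary methoxyacetate and the C18 dienyl iodide.
4. The iodide comes from sorbyl acetate and 12-bromododecan-1-ol (copper-catalysed Grignard coupling, Appel iodination).
5. Rings: the 1,2-dioxine is the only ring and is closed in the last step.

Key step: step 9

Assumption: the 8-phenylmenthol enantiomer is taken to be the one whose ester directs O2 to the enolate face that gives the (2R)-peroxyketal; the sense of induction is to be found on the first run.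

## Route

Step 1
Reactants: 1 methyl (2E)-4-bromobut-2-enoate; 2 triphenylphosphine
Product: 3 [(2E)-4-methoxy-4-oxobut-2-en-1-yl]triphenylphosphonium bromide
Conditions: toluene, rt, 16 h; filter
Reagents that add atoms: none
Why: SN2 quaternisation of the phosphine by the allylic bromide (phosphonium salt formation) should give the crystalline salt that carries C3, C4 and the CH2CO2Me arm, with the E-enoate kept and no stereocentre formed.

Step 2
Reactants: 4 12-bromododecan-1-ol; 5 (2E,4E)-hexa-2,4-dien-1-yl acetate
Product: 8 (14E,16E)-octadeca-14,16-dien-1-ol, via chloromagnesium alkoxide 6 (not isolated), via Grignard reagent 7 (not isolated)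
Conditions: i-PrMgCl (1.0 equiv), THF, 0 °C; Mg, 45 °C; then 5, Li2CuCl4 (3 mol%), −20 → 0 °C; aq. NH4Cl
Reagents that add atoms: none
Why: Copper-catalysed coupling of an alkyl Grignard reagent with a primary allylic acetate (Fouquet–Schlosser/Kochi type) should substitute at the CH2–OAc carbon and so keep the conjugated E,E-diene, the hydroxyl being masked in the flask as its magnesium alkoxide.

Step 3
Reactants: 8 (14E,16E)-octadeca-14,16-dien-1-ol
Product: 9 (2E,4E)-18-iodooctadeca-2,4-diene
Conditions: I2, PPh3, imidazole, CH2Cl2, 0 °C → rt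
Reagents that add atoms: iodine, II
Why: Appel-type iodination converts the primary alcohol into the iodide under neutral conditions that should leave the diene geometry intact.

Step 4
Reactants: 10 8-phenylmenthol (enantiomer giving the (2R)-peroxyketal in step 6); 11 methoxyacetyl chloride
Product: 12 5-methyl-2-(2-phenylpropan-2-yl)cyclohexyl methoxyacetate
Conditions: pyridine, DMAP (cat.), CH2Cl2, 0 °C → rt
Reagents that add atoms: none
Why: Acylation of the secondary alcohol by the acid chloride (pyridine/DMAP esterification) installs the recoverable chiral controller without touching its stereocentres.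

Step 5
Reactants: 12 5-methyl-2-(2-phenylpropan-2-yl)cyclohexyl methoxyacetate; 9 (2E,4E)-18-iodooctadeca-2,4-diene
Product: 14 5-methyl-2-(2-phenylpropan-2-yl)cyclohexyl (16E,18E)-2-methoxyicosa-16,18-dienoate (both C2 epimers), via lithium enolate 13 (not isolated)
Conditions: LiN(i-Pr)2, THF, −78 °C; then 9, DMPU, −78 → −20 °C
Reagents that add atoms: none
Why: C-alkylation of the lithium enolate of an α-alkoxy ester with a primary iodide builds the bond between future C6 and the side chain; the configuration of the new C2 centre is irrelevant because enolisation in step 6 erases it.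

Step 6
Reactants: 14 5-methyl-2-(2-phenylpropan-2-yl)cyclohexyl (16E,18E)-2-methoxyicosa-16,18-dienoate
Product: 16 5-methyl-2-(2-phenylpropan-2-yl)cyclohexyl (2R,16E,18E)-2-hydroperoxy-2-methoxyicosa-16,18-dienoate, via lithium enolate 15 (not isolated)
Conditions: LiN(i-Pr)2 (1.1 equiv), THF, −78 → −40 °C; enolate added to O2-saturated THF, −78 °C; AcOH, −78 °C; chromatography
Reagents that add atoms: dioxygen, O=O
Why: α-Hydroperoxidation of an ester enolate with molecular oxygen (enolate autoxidation, quenched cold) creates the peroxyketal carbon, future C6: in the lithium-chelated tetrasubstituted enolate the phenyl ring of the auxiliary should cover one face so that O2 is taken up on the other, and the minor diastereomer is removed by chromatography.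

Step 7
Reactants: 16 5-methyl-2-(2-phenylpropan-2-yl)cyclohexyl (2R,16E,18E)-2-hydroperoxy-2-methoxyicosa-16,18-dienoate
Product: 17 5-methyl-2-(2-phenylpropan-2-yl)cyclohexyl (2R,16E,18E)-2-methoxy-2-[(triethylsilyl)peroxy]icosa-16,18-dienoate
Conditions: Et3SiCl, imidazole, DMF, 0 °C
Reagents that add atoms: chlorotriethylsilane, CC[Si](Cl)(CC)CC
Why: O-Silylation of the hydroperoxide masks the acidic OOH before hydride reduction; C6 is not involved.

Step 8
Reactants: 17 5-methyl-2-(2-phenylpropan-2-yl)cyclohexyl (2R,16E,18E)-2-methoxy-2-[(triethylsilyl)peroxy]icosa-16,18-dienoate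
Product: 18 (2R,16E,18E)-2-methoxy-2-[(triethylsilyl)peroxy]icosa-16,18-dienal
Conditions: i-Bu2AlH (1.2 equiv), CH2Cl2, −78 °C; aq. potassium sodium tartrate
Reagents that add atoms: none
Why: Partial reduction of the ester with i-Bu2AlH at −78 °C should stop at the aluminium hemiacetal, which the α-methoxy group chelates, and release the aldehyde and the auxiliary on work-up; quaternary C6 cannot epimerise.

Step 9
Reactants: 18 (2R,16E,18E)-2-methoxy-2-[(triethylsilyl)peroxy]icosa-16,18-dienal; 3 [(2E)-4-methoxy-4-oxobut-2-en-1-yl]triphenylphosphonium bromide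
Product: 22 xestin A methyl 2-[(3R,6R)-6-methoxy-6-[(14E,16E)-octadeca-14,16-dien-1-yl]-3,6-dihydro-1,2-dioxin-3-yl]acetate, via hydroperoxy aldehyde 19 (not isolated), via phosphonium adduct 20 (not isolated), via ylide 21 (not isolated)
Conditions: 3 (1.2 equiv), K2CO3 (0.2 equiv), MeOH, −10 °C; then solvent exchange to THF, KN(SiMe3)2 (1.1 equiv), −78 → −40 °C; AcOH
Reagents that add atoms: none
Why: Proposed new method: K2CO3/MeOH cleaves the Si–OO bond to give 19, whose peroxide anion adds at C3 of 3 (the enoate carbon β to the ester, equally reached through the vinylphosphonium tautomer) and is fixed by solvent protonation as salt 20; after the switch to THF, KN(SiMe3)2 makes the non-stabilised ylide 21, which closes on the neighbouring aldehyde carbon C5 by intramolecular Wittig olefination and expels Ph3P=O. The closest known reaction type is the Schweizer annulation (alkoxide or phenoxide carbonyl compounds plus vinylphosphonium salts give 2,5-dihydrofurans and 2H-chromenes by oxa-Michael addition and intramolecular Wittig reaction), joined to the known base-mediated conjugate addition of hydroperoxides to enoates in protic solvent; a hydroperoxide as the Michael donor in such an annulation is not known. The 3,6-dihydro-1,2-dioxine, the only ring, closes in the Wittig stage by C4–C5 bond formation within a six-membered array (O2–C3 having joined the two fragments), so the new alkene can only be cis. C6 comes unchanged from 18 because base cannot ionise the peroxyketal, whereas C3 is created in the intermolecular oxa-Michael stage under nothing more than remote 1,4-influence of C6 across the O–O bond, so the substrate secures no more than a modest bias and any (3S) epimer formed, a diastereomer, is removed by chromatography. The selectivity the step does need is chemoselectivity, Michael addition before any Wittig event, and it is secured by the protic first stage, which brings the acidities of OOH and of the P–CH2 group close together, holds the aldehyde as its methyl hemiacetal and protonates the ester enolate before it can attack the O–O bond. The cold, short second stage should let ring closure outrun β-elimination of the peroxide from 21 and Kornblum–DeLaMare cleavage of the product.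

## Compound list

1 | methyl (2E)-4-bromobut-2-enoate | COC(=O)/C=C/CBr | starting material
2 | triphenylphosphine | c1ccc(cc1)P(c1ccccc1)c1ccccc1 | starting material
3 | [(2E)-4-methoxy-4-oxobut-2-en-1-yl]triphenylphosphonium bromide | COC(=O)/C=C/C[P+](c1ccccc1)(c1ccccc1)c1ccccc1.[Br-] | intermediate
4 | 12-bromododecan-1-ol | OCCCCCCCCCCCCBr | starting material
5 | (2E,4E)-hexa-2,4-dien-1-yl acetate (sorbyl acetate) | C/C=C/C=C/COC(C)=O | starting material
6 | chloromagnesium 12-bromododecan-1-olate | Cl[Mg]OCCCCCCCCCCCCBr | intermediate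
7 | [12-(chloromagnesiooxy)dodecyl]magnesium bromide | Cl[Mg]OCCCCCCCCCCCC[Mg]Br | intermediate
8 | (14E,16E)-octadeca-14,16-dien-1-ol | C/C=C/C=C/CCCCCCCCCCCCCO | intermediate
9 | (2E,4E)-18-iodooctadeca-2,4-diene | C/C=C/C=C/CCCCCCCCCCCCCI | intermediate
10 | 8-phenylmenthol, 5-methyl-2-(2-phenylpropan-2-yl)cyclohexan-1-ol (one enantiomer; auxiliary drawn without its configuration here and in 12–17 and F8) | OC1CC(C)CCC1C(C)(C)c1ccccc1 | starting material
11 | methoxyacetyl chloride | COCC(=O)Cl | starting material
12 | 5-methyl-2-(2-phenylpropan-2-yl)cyclohexyl methoxyacetate | COCC(=O)OC1CC(C)CCC1C(C)(C)c1ccccc1 | intermediate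
13 | lithium enolate of 12 (OMe syn to OLi, chelated) | CO/C=C(\O[Li])OC1CC(C)CCC1C(C)(C)c1ccccc1 | intermediate
14 | 5-methyl-2-(2-phenylpropan-2-yl)cyclohexyl (16E,18E)-2-methoxyicosa-16,18-dienoate (both C2 epimers) | C/C=C/C=C/CCCCCCCCCCCCCC(OC)C(=O)OC1CC(C)CCC1C(C)(C)c1ccccc1 | intermediate
15 | lithium enolate of 14 (OMe syn to OLi, chelated) | C/C=C/C=C/CCCCCCCCCCCCC/C(OC)=C(/O[Li])OC1CC(C)CCC1C(C)(C)c1ccccc1 | intermediate
16 | 5-methyl-2-(2-phenylpropan-2-yl)cyclohexyl (2R,16E,18E)-2-hydroperoxy-2-methoxyicosa-16,18-dienoate | C/C=C/C=C/CCCCCCCCCCCCC[C@](OC)(C(=O)OC1CC(C)CCC1C(C)(C)c1ccccc1)OO | intermediate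
17 | 5-methyl-2-(2-phenylpropan-2-yl)cyclohexyl (2R,16E,18E)-2-methoxy-2-[(triethylsilyl)peroxy]icosa-16,18-dienoate | C/C=C/C=C/CCCCCCCCCCCCC[C@](OC)(C(=O)OC1CC(C)CCC1C(C)(C)c1ccccc1)OO[Si](CC)(CC)CC | intermediate
18 | (2R,16E,18E)-2-methoxy-2-[(triethylsilyl)peroxy]icosa-16,18-dienal | C/C=C/C=C/CCCCCCCCCCCCC[C@](OC)(C=O)OO[Si](CC)(CC)CC | intermediate
19 | (2R,16E,18E)-2-hydroperoxy-2-methoxyicosa-16,18-dienal | C/C=C/C=C/CCCCCCCCCCCCC[C@](OC)(C=O)OO | intermediate
20 | [4-methoxy-2-{[(2R,16E,18E)-2-methoxy-1-oxoicosa-16,18-dien-2-yl]peroxy}-4-oxobutyl]triphenylphosphonium bromide (both epimers at the new peroxide carbon) | C/C=C/C=C/CCCCCCCCCCCCC[C@](OC)(C=O)OOC(CC(=O)OC)C[P+](c1ccccc1)(c1ccccc1)c1ccccc1.[Br-] | intermediate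
21 | methyl 3-{[(2R,16E,18E)-2-methoxy-1-oxoicosa-16,18-dien-2-yl]peroxy}-4-(triphenyl-λ5-phosphanylidene)butanoate | C/C=C/C=C/CCCCCCCCCCCCC[C@](OC)(C=O)OOC(CC(=O)OC)C=P(c1ccccc1)(c1ccccc1)c1ccccc1 | intermediate
22 | xestin A, methyl 2-[(3R,6R)-6-methoxy-6-[(14E,16E)-octadeca-14,16-dien-1-yl]-3,6-dihydro-1,2-dioxin-3-yl]acetate | C/C=C/C=C/CCCCCCCCCCCCC[C@]1(OC)C=C[C@@H](CC(=O)OC)OO1 | target

## Summary and risks

Total step count: 9. Longest linear sequence: 7 steps (steps 2, 3, 5, 6, 7, 8, 9).

Steps most likely to fail:

1. Step 9 (Proposed new method).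
   - What may go wrong: proton transfer from the P–CH2 group to the peroxide anion, followed by intermolecular Wittig reaction of the conjugated ylide so formed (open-chain dienoates of mixed geometry); base-induced C5–C6 fragmentation of the α-peroxy aldehyde; lack of facial control at C3.
   - Fallback (known chemistry, olefination first and C–O ring closure last): it sets out from 18 and 3 and returns at 22. Salt 3 is deprotonated with NaN(SiMe3)2 (THF, −78 °C) to the conjugated ylide methyl (2E)-4-(triphenyl-λ5-phosphanylidene)but-2-enoate F1. This is condensed with 18 in an ordinary intermolecular Wittig reaction to methyl (2E,4Z,6R,20E,22E)-6-methoxy-6-[(triethylsilyl)peroxy]tetracosa-2,4,20,22-tetraenoate F2; the 4E isomer, which cannot cyclise, is removed by chromatography. Bu4NF/AcOH frees the hydroperoxide methyl (2E,4Z,6R,20E,22E)-6-hydroperoxy-6-methoxytetracosa-2,4,20,22-tetraenoate F3. Et2NH in CF3CH2OH then closes the ring by 6-exo oxa-Michael addition of the hydroperoxide to the enoate, giving 22 after separation from any C3 epimer.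

2. Step 6.
   - What may go wrong: insufficient facial discrimination when the enolate takes up O2, together with difficult chromatographic separation of two lipophilic diastereomers.
   - Fallback (racemic series and resolution instead of auxiliary control): it sets out from 9 and returns at 18. Commercial methyl methoxyacetate is alkylated with 9 (LiN(i-Pr)2, THF/DMPU) to racemic methyl (16E,18E)-2-methoxyicosa-16,18-dienoate F4. This is oxygenated in the same way (LiN(i-Pr)2, O2) to racemic methyl (16E,18E)-2-hydroperoxy-2-methoxyicosa-16,18-dienoate F5, silylated to methyl (16E,18E)-2-methoxy-2-[(triethylsilyl)peroxy]icosa-16,18-dienoate F6, and reduced with i-Bu2AlH to racemic (16E,18E)-2-methoxy-2-[(triethylsilyl)peroxy]icosa-16,18-dienal F7. The enantiomers of F7 are separated by preparative chromatography on a chiral stationary phase; the (2R) enantiomer is 18.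

3. Step 8.
   - What may go wrong: hydride attack on the O–O bond of the silyl peroxide, or over-reduction past the aldehyde because the ester is hindered.
   - Fallback (hydride-stable peroxide cap, full reduction and reoxidation): it sets out from 16 and returns at 19. The hydroperoxide is capped with 2-methoxypropene/PPTS as 5-methyl-2-(2-phenylpropan-2-yl)cyclohexyl (2R,16E,18E)-2-methoxy-2-[(2-methoxypropan-2-yl)peroxy]icosa-16,18-dienoate F8. The ester is reduced fully with excess i-Bu2AlH to (2R,16E,18E)-2-methoxy-2-[(2-methoxypropan-2-yl)peroxy]icosa-16,18-dien-1-ol F9 and reoxidised with Dess–Martin periodinane to (2R,16E,18E)-2-methoxy-2-[(2-methoxypropan-2-yl)peroxy]icosa-16,18-dienal F10. AcOH/THF/H2O removes the cap to give 19 in solution, which enters step 9 at its first stage.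

Further compounds
F1 | step 9 | methyl (2E)-4-(triphenyl-λ5-phosphanylidene)but-2-enoate | COC(=O)/C=C/C=P(c1ccccc1)(c1ccccc1)c1ccccc1
F2 | step 9 | methyl (2E,4Z,6R,20E,22E)-6-methoxy-6-[(triethylsilyl)peroxy]tetracosa-2,4,20,22-tetraenoate | C/C=C/C=C/CCCCCCCCCCCCC[C@](OC)(/C=C\C=C\C(=O)OC)OO[Si](CC)(CC)CC
F3 | step 9 | methyl (2E,4Z,6R,20E,22E)-6-hydroperoxy-6-methoxytetracosa-2,4,20,22-tetraenoate | C/C=C/C=C/CCCCCCCCCCCCC[C@](OC)(/C=C\C=C\C(=O)OC)OO
F4 | step 6 | racemic methyl (16E,18E)-2-methoxyicosa-16,18-dienoate | C/C=C/C=C/CCCCCCCCCCCCCC(OC)C(=O)OC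
F5 | step 6 | racemic methyl (16E,18E)-2-hydroperoxy-2-methoxyicosa-16,18-dienoate | C/C=C/C=C/CCCCCCCCCCCCCC(OC)(OO)C(=O)OC
F6 | step 6 | racemic methyl (16E,18E)-2-methoxy-2-[(triethylsilyl)peroxy]icosa-16,18-dienoate | C/C=C/C=C/CCCCCCCCCCCCCC(OC)(OO[Si](CC)(CC)CC)C(=O)OC
F7 | step 6 | racemic (16E,18E)-2-methoxy-2-[(triethylsilyl)peroxy]icosa-16,18-dienal | C/C=C/C=C/CCCCCCCCCCCCCC(OC)(C=O)OO[Si](CC)(CC)CC
F8 | step 8 | 5-methyl-2-(2-phenylpropan-2-yl)cyclohexyl (2R,16E,18E)-2-methoxy-2-[(2-methoxypropan-2-yl)peroxy]icosa-16,18-dienoate | C/C=C/C=C/CCCCCCCCCCCCC[C@](OC)(C(=O)OC1CC(C)CCC1C(C)(C)c1ccccc1)OOC(C)(C)OC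
F9 | step 8 | (2R,16E,18E)-2-methoxy-2-[(2-methoxypropan-2-yl)peroxy]icosa-16,18-dien-1-ol | C/C=C/C=C/CCCCCCCCCCCCC[C@](OC)(CO)OOC(C)(C)OC
F10 | step 8 | (2R,16E,18E)-2-methoxy-2-[(2-methoxypropan-2-yl)peroxy]icosa-16,18-dienal | C/C=C/C=C/CCCCCCCCCCCCC[C@](OC)(C=O)OOC(C)(C)OC
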